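**One-step world.** A one-step world has each initiator molecule begin a chain at the first instant, and chain length is then a charge ratio times a conversion. I had to choose the feed for the next run, ochre or grey, and I wanted the longer chains.

| setting | Monday's | Saturday's | ochre | grey |
|---|---|---|---|---|
| free monomer | 0.041 M (fed, over 2.5 min) | 0.16 M (fed, over 2.5 min) | 0.081 M (fed, over 2.5 min) | 0.081 M (fed, over 1.2 min) |
| protic impurity | 0.0243 M | 0.0243 M | 0.0243 M | 0.0243 M |
| initiator | 0.63 mol% | 0.63 mol% | 0.63 mol% | 0.63 mol% |
| remark | run made earlier | run made earlier |  |  |
| time |  |  | 2.5 min | 2.5 min |

| run | time / min | monomer in chains / % |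
|---|---|---|
| Monday's | 0.167 | 4 |
| Monday's | 0.500 | 6 |
| Monday's | 0.833 | 0 |
| Monday's | 1.33 | 1 |
| Monday's | 2.00 | 3 |
| Monday's | 2.50 | 5 |
| Monday's | 3.00 | 4 |
| Saturday's | 0.417 | 0 |
| Saturday's | 0.833 | 3 |
| Saturday's | 1.33 | 4 |
| Saturday's | 1.50 | 8 |
| Saturday's | 2.00 | 20 |
| Saturday's | 2.50 | 37 |
| Saturday's | 3.00 | 55 |

(standard deviation of a reading: 2 percentage points)

- the average divides the monomer in chains by the number of chains begun, living and dead together
- the earlier runs do not show the number of chains; that part of a forecast is a guess
- percentages count the whole charge, also what has not yet gone in

- which of the two ends with the longer chains by the average number of monomer units in a chain (chains begun, living or dead) ("neither" if they lie within 10%) (ochre / grey / neither)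
- average number of monomer units in a chain (chains begun, living or dead) at the end, ochre
- average number of monomer units in a chain (chains begun, living or dead) at the end, grey

**Charge length.** I called D the charge length, the free monomer charged per initiator charged, 159. The number-average degree of polymerisation is then D·u/i, where u is the share of the free monomer charge in chains and i the share of the initiator charge used. In decimal logarithms, log D is 2.20. Since i cannot pass one, D·u is a floor on the length.

**My reckoning.** At 2.50 min, Monday's reading was 5% and Saturday's 37%, so on logarithmic axes the share in chains rose with the charge at a slope of 1.47. Monday's scatter of 2 percentage points stays in that reading. Carried to ochre's charge, the slope gave u near 13.6%. The logarithm of that share is −0.866, which leaves 1.33, an estimated floor of 21.6 for ochre. Grey's feed of 0.0675 M min⁻¹ was faster than ochre's 0.0324 M min⁻¹, so grey had received its whole charge 1.30 min sooner. I therefore put grey's u higher and chose grey, without a figure for i, which the earlier runs do not show.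

**The forecast.** The forecast also chose grey, with 9 for ochre and 42 for grey, from expected conversions of about 5% and 25%. Its ochre figure lies below my estimated floor. Of the chain count it said: “The chain count is a guess, so the ranges are wide.”

**The flask.**

    free monomer + initiator → living end + monomer in chains (k = 0.0910 M⁻¹ s⁻¹)
    free monomer + living end → monomer in chains + living end, rate k2*[living end]*[free monomer] (k = 29.0 M⁻¹ s⁻¹)
    protic impurity + free monomer → quenched substrate (k = 0.460 M⁻¹ s⁻¹)

The longer chains were grey's, 98.0 against 65.6 for ochre. In ochre at 2.50 min, 13.1% of the free monomer was in chains and 68.3% of the initiator was left, so i was 31.7% and D·u/i came to 65.7. Ochre left until 6.0 min had 58.4% in chains and 58.1% of its initiator used, so its length stood at D, 159.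

All runs are calculated for an exercise; the scatter is artificial.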